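## Structural features

Betaethrin E is an achiral diaryl ether: two benzene rings joined through one oxygen. Ring A is a methyl benzoate with the ester at C1, a phenol at C2 that is hydrogen-bonded to the ester carbonyl, a methyl group at C4 and the ether oxygen at C6, so the ester sits between two oxygens. Ring B carries the palmitoyloxymethyl group at C1, the ether oxygen at C2, a free phenol at C3 and a methoxy group at C5, with hydrogens at C4 and C6. The ether oxygen is therefore flanked by three ortho substituents: CO2Me on ring A, and CH2O and OH on ring B. There is no stereocentre, so no stereocentres stand next to each other; the only stereochemical element on the way is an enol ether double bond that ends inside ring B. The fragile groups are the benzylic palmitate (hydrogenolysis, ionisation of the benzylic C-O bond, acyl transfer under base), the two phenols of different acidity and, less so, the hindered methyl ester. The difficulty is twofold: a tri-ortho-substituted aryl-O-aryl bond is a poor target for metal-mediated coupling or nucleophilic aromatic substitution, and the three oxygens of ring B (O2 arylated, O3 free, O5 methylated) must be told apart. The key step exploits the meta relation of C3-OH and C5-OMe with C4-H between them: C3 comes from a ketene carbonyl carbon, C4 and C5 (with its methoxy group) from methoxyacetylene, C6 from a diazo carbon, and C1 and C2 from a vinyl group that already carries the CH2O arm and the ring A oxygen.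

## Logic of the disconnections

21 is cut at the acyl C-O bond of the benzylic ester, giving 19 and 20. The benzylic palmitate is the group least able to survive reduction, base or ionising acid, so it is made last. The cut removes sixteen carbons and leaves a triol. The forward step must acylate the primary alcohol and leave both phenols untouched.

19 is traced to 18 by placing a silyl group on the CH2O oxygen (O-Si bond). This oxygen must be masked while a ketene is present: a free hydroxyl would close a butenolide onto the ketene carbon, and an ester at this allylic position beside an enone would act as a leaving group. The ring A phenol is left free. It is hydrogen-bonded to the ester and less nucleophilic than the phenol that the annulation itself creates, so masking it would remove no failure mode, and one fluoride step becomes the whole deprotection with no hydrogenolysis near the benzylic C-O bond. The forward step must remove silicon under conditions too mild to touch the esters.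

18 is cut at four ring B bonds, C1-C6, C3-C4, C5-C6 and C2-C3, giving 10 and 13. This removes ring B together with its oxygen pattern: O3 and O5 emerge already differentiated, and the crowded C2-O bond is moved back to an acyclic stage. A tetrasubstituted arene is reduced to a diazoketone chain and a two-carbon alkyne. The forward step demands the correct orientation of 13 on the ketene and an aryl enol ether that survives light.

10 is cut at the C6-N bond and leads to 8. Diazo transfer to a methyl ketone replaces acylation of diazomethane by a conjugated acid chloride. That older path is hazardous, is threatened by dipolar addition to the double bond, and would first need saponification of an acrylate ester beside the ring A methyl ester, where hydroxide could also expel the aryloxide. The demand is selective enolisation of the methyl group in the presence of the vinylogous ester.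

8 is cut at the O-C2 bond into 6 and 7. At this stage C2 is the beta carbon of an enone, so the hindered oxygen-carbon bond is formed by addition-elimination and no aryl ether coupling is needed. 7 is symmetric, so either hydroxyl may react. The forward step must stop after one hydroxyl has reacted.

6 is traced through 5 to 4 (C-Br bond, bromination then loss of HBr), 4 to 3 (O-Si bond), and 3 to 1 and 2 (the bond between the alpha carbon and the CH2O carbon, by Morita-Baylis-Hillman reaction). This builds the CH2O arm on the enone from two bulk chemicals. The demand is that HBr is lost towards the bromomethyl group and not towards the silyloxymethyl arm.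

13 is traced through 12 to 11 by two eliminations (one C-O and the C-Cl bond). The demand is the handling of a volatile alkyne, which is distilled straight into the solvent of the key step.

## Other disconnections considered

Alternative 1: The cut runs through ring A at C1-C6 and C3-C4 and leaves ring B complete. In the forward step the sodium enolate of methyl 3-oxo-4-(triphenylphosphoranylidene)butanoate A3 would attack the chlorine-bearing carbon of the beta-aryloxy-beta-chloro enone A2, which carries the finished ring B with its palmitate and an allyl ether on O3. Loss of chloride forms C1-C6, the ylide carbon then olefinates the methyl ketone to form C3-C4, and tautomerisation gives the salicylate A1, one deallylation from the target.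
- In its favour: ring A arrives with OH, CH3 and ester placed without any regiochemical choice, and the palmitate is already present.
- Better than the chosen plan: the end game is one step against two from 18, and there is no photochemistry, diazo compound or volatile alkyne.
- Against it: ring B must be prepared beforehand as a differentiated catechol (O2 free, O3 allylated) with the methoxy and palmitoyloxymethyl groups in place. That is the very problem the chosen plan solves by annulation.
- Against it: the addition intermediate could expel the aryloxide instead of chloride, which would cut ring B off, and a basic enolate meets an enolisable benzylic palmitate.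
- Comparison: on structure the plans are equal in that neither makes an aryl-oxygen bond on a finished arene. On mechanism this plan rests on leaving-group discrimination at one carbon, the chosen plan on the polarity of an ynol ether. On step economy the short end game is expected to be offset by the separate synthesis of the ring B phenol, so the total should not be lower than nine.

Alternative 2: The cut takes the ring A C6-O bond and the C1-carboxyl bond. In the forward step a fluoride source acts on the silylaryl triflate A5 to release an aryne. The phenoxide of the ring B phenol A6 adds at C6, remote from the benzyloxy group, and the aryl anion at C1, stabilised by the neighbouring benzyloxy group, takes up carbon dioxide A7 to give the acid A4. No ring closes.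
- In its favour: two bonds at the crowded carbon pair form in one operation near room temperature without a transition metal.
- Better than the chosen plan: it is the most convergent of the four plans, joining two complete aromatic halves. Equal: regiocontrol, since the inductive bias of a 3-alkoxy aryne places the carboxyl between the two oxygens.
- Against it: the aryl anion is protonated more readily than carboxylated if any proton source is present, and the phenoxide can bind A7 as a carbonate.
- Against it: fluoride threatens the silyl ether of A6, and A6 is again a pre-differentiated catechol; A5 needs a synthesis of its own.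
- Against it: after A4 come esterification, removal of two benzyl groups by hydrogenolysis beside a benzylic C-O bond, desilylation and acylation, against two steps from 18.
- Comparison: the aryne route forms the ether on an aromatic carbon by a high-energy intermediate, the chosen plan on a vinyl carbon by addition-elimination. Overall step count is expected to be higher.

Alternative 3: The cut takes ring B bonds C1-C2 and C4-C5 and places ring B at the oxidation level of a cyclohexane-1,3-dione. In the forward step the aryloxyacetone A9, held as its carboxylate, would add through its oxygen-bearing methylene to the beta carbon of ethyl (E)-4-(tert-butyldimethylsilyloxy)but-2-enoate A10 (C1-C2). The methyl ketone enolate would then close onto the ester (C4-C5) to give the racemic trans dione A8.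
- In its favour: cheap reagents, an alkoxide base, no light, no diazo compound, and the ether oxygen is attached by plain O-alkylation of a phenol.
- Better than the chosen plan: cost and ease of scale-up of the key step. Equal: it also avoids any aryl-oxygen coupling.
- Against it: ring B is two hydrogens short of aromatic, so a dehydrogenation is needed, and the two carbonyl oxygens must then be differentiated (O5 methylated, O3 free). The chosen plan delivers this pattern directly.
- Against it: two stereocentres are made only to be destroyed. The free acid, needed because an ester ortho to the oxyacetone chain would invite Dieckmann-type closure to a benzofuranone, must later be re-esterified, and a benzyl group must be removed by hydrogenolysis.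
- Comparison: about six operations are expected after A8 against two after 18, so step economy favours the chosen plan.

Key step: step 7

Remark on the chemistry: the target has no stereocentre, and the enol ether geometry of 6, 8 and 10 is not critical, since addition-elimination should settle on the E isomer and either geometry of the vinylketene leads to the same arene.

## Route

Step 1
Reactants: 1 but-3-en-2-one (methyl vinyl ketone); 2 formaldehyde (37% aqueous solution)
Product: 3 3-(hydroxymethyl)but-3-en-2-one
Conditions: DABCO (10 mol%), THF/H2O, rt
Reagents that add atoms: none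
Why: Morita-Baylis-Hillman reaction: the amine adds to the enone, the enolate attacks formaldehyde through its alpha carbon, and loss of the amine restores the enone; formaldehyde is the most reactive aldehyde partner, which should hold back dimerisation of 1.

Step 2
Reactants: 3 3-(hydroxymethyl)but-3-en-2-one
Product: 4 3-{[(tert-butyldimethylsilyl)oxy]methyl}but-3-en-2-one
Conditions: TBSCl, imidazole, CH2Cl2, 0 °C to rt
Reagents that add atoms: tert-butyldimethylsilyl chloride, CC(C)(C)[Si](C)(C)Cl
Why: Standard silylation of a primary alcohol; the silyl ether is neither a nucleophile nor a leaving group and should tolerate bromine with amine, amide base, light and a ketene.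

Step 3
Reactants: 4 3-{[(tert-butyldimethylsilyl)oxy]methyl}but-3-en-2-one
Product: 6 (E)-4-bromo-3-{[(tert-butyldimethylsilyl)oxy]methyl}but-3-en-2-one, via dibromide 5 (not isolated)
Conditions: Br2, CH2Cl2, -78 to 0 °C; then Et3N, 0 °C to rt
Reagents that add atoms: bromine, BrBr
Why: Bromination-dehydrobromination: bromine adds across the enone double bond and, as the alpha carbon has no hydrogen, the amine should remove the more acidic proton of the CH2Br group with loss of the tertiary alpha bromide, as in the known preparation of 3-bromomethacrylates; the E isomer, with bromine anti to the acetyl group, is the less strained one.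

Step 4
Reactants: 6 (E)-4-bromo-3-{[(tert-butyldimethylsilyl)oxy]methyl}but-3-en-2-one; 7 methyl 2,6-dihydroxy-4-methylbenzoate
Product: 8 methyl 2-{[(1E)-2-{[(tert-butyldimethylsilyl)oxy]methyl}-3-oxobut-1-en-1-yl]oxy}-6-hydroxy-4-methylbenzoate
Conditions: K2CO3, DMF, 0 °C to rt (7 in twofold excess)
Reagents that add atoms: none
Why: Conjugate addition-elimination (vinylic substitution) of the phenoxide on the beta-bromo enone, the enolate intermediate expelling bromide; after the first substitution the remaining hydroxyl is locked in a hydrogen bond to the ester carbonyl and is much less nucleophilic, which together with the excess of 7 should stop the reaction at one hydroxyl, and the reversible addition should settle on the E enol ether.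

Step 5
Reactants: 8 methyl 2-{[(1E)-2-{[(tert-butyldimethylsilyl)oxy]methyl}-3-oxobut-1-en-1-yl]oxy}-6-hydroxy-4-methylbenzoate
Product: 10 methyl 2-{[(1E)-4-diazo-2-{[(tert-butyldimethylsilyl)oxy]methyl}-3-oxobut-1-en-1-yl]oxy}-6-hydroxy-4-methylbenzoate, via trifluoroacetyl ketone 9 (not isolated)
Conditions: LiN(SiMe3)2 (2.2 equiv), THF, -78 °C; CF3CO2CH2CF3; then 4-AcNHC6H4SO2N3, Et3N, H2O, MeCN, rt
Reagents that add atoms: 4-acetamidobenzenesulfonyl azide, CC(=O)Nc1ccc(cc1)S(=O)(=O)N=[N+]=[N-]
Why: Detrifluoroacetylative diazo transfer: the first equivalent of base is taken by the phenol, the second forms the kinetic methyl enolate, Claisen-type trifluoroacetylation activates that carbon for diazo transfer, and retro-Claisen loss of trifluoroacetate leaves the diazoketone; the method is the established one for alpha'-diazo enones and needs neither diazomethane nor an acid chloride.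

Step 6
Reactants: 11 chloroacetaldehyde dimethyl acetal (2-chloro-1,1-dimethoxyethane)
Product: 13 methoxyacetylene (methoxyethyne), via sodium methoxyacetylide 12 (not isolated)
Conditions: NaNH2 (3 equiv), liq. NH3, -33 °C; then sat. aq. NaCl, -70 °C; distil into cold ClCH2CH2Cl
Reagents that add atoms: none
Why: Classical double elimination: amide removes methanol and then HCl, and deprotonation of the alkyne to its sodium salt protects it from further attack until the aqueous quench; the product has no beta hydrogen on oxygen and so cannot fragment to ketene on warming.

Step 7
Reactants: 10 methyl 2-{[(1E)-4-diazo-2-{[(tert-butyldimethylsilyl)oxy]methyl}-3-oxobut-1-en-1-yl]oxy}-6-hydroxy-4-methylbenzoate; 13 methoxyacetylene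
Product: 18 methyl 2-[2-{[(tert-butyldimethylsilyl)oxy]methyl}-6-hydroxy-4-methoxyphenoxy]-6-hydroxy-4-methylbenzoate, via vinylketene 14 (not isolated), via vinylcyclobutenone 15 (not isolated), via dienylketene 16 (not isolated), via cyclohexadienone 17 (not isolated)
Conditions: hν (Pyrex, 300-366 nm), 13 (4 equiv), ClCH2CH2Cl, 5 °C, sealed tube; then 80 °C
Reagents that add atoms: none
Why: Irradiation of 10 expels N2 and the vinyl group shifts from the carbonyl carbon to the former diazo carbon (Wolff rearrangement, new bond C1-C6), giving vinylketene 14. The electron-rich unsubstituted carbon of 13 attacks the ketene carbonyl carbon and the methoxy-bearing carbon bonds to the ketene alpha carbon, a polarity-controlled [2+2] cycloaddition that forms C3-C4 and C5-C6 and closes the transient four-membered ring of 15. Four-electron electrocyclic opening of 15, completed by warming, gives dienylketene 16, whose six-electron electrocyclic closure joins the ketene carbon to the aryloxy-bearing vinyl carbon (C2-C3) and closes ring B as cyclohexadienone 17; enolisation then gives phenol 18 and removes the only sp3 centre, so no stereocentre remains to be controlled. The closest known reaction type is the photochemical Wolff variant of the Danheiser benzannulation of alpha'-diazo enones with alkoxy- and silyloxyacetylenes to resorcinol monoethers, here applied to a vinylketene whose terminal carbon bears an aryloxy group. The step needs regioselectivity in the [2+2] addition, which the ynol ether polarity secures and which places OMe meta to the new OH, and it needs the ketene to be taken by 13 and not by a phenol, which the excess of 13 and the low nucleophilicity of the hydrogen-bonded ring A phenol should secure. The E enol ether holds the aryloxy group on the outside of the closing triene, and a Z isomer formed by light would converge on the same arene. The methyl ester, the silyl ether and the aryl enol ether are spectators.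

Step 8
Reactants: 18 methyl 2-[2-{[(tert-butyldimethylsilyl)oxy]methyl}-6-hydroxy-4-methoxyphenoxy]-6-hydroxy-4-methylbenzoate
Product: 19 methyl 2-hydroxy-6-[2-hydroxy-6-(hydroxymethyl)-4-methoxyphenoxy]-4-methylbenzoate
Conditions: Bu4NF, AcOH, THF, 0 °C to rt
Reagents that add atoms: none
Why: Fluoride cleavage of a primary silyl ether, driven by the strength of the Si-F bond; the acetic acid buffer keeps both phenols protonated and spares the methyl ester.

Step 9
Reactants: 19 methyl 2-hydroxy-6-[2-hydroxy-6-(hydroxymethyl)-4-methoxyphenoxy]-4-methylbenzoate; 20 palmitoyl chloride (hexadecanoyl chloride)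
Product: 21 betaethrin E, [3-hydroxy-2-(3-hydroxy-2-methoxycarbonyl-5-methylphenoxy)-5-methoxyphenyl]methyl hexadecanoate
Conditions: 2,4,6-collidine, CH2Cl2, -40 to 0 °C (20, 1.05 equiv)
Reagents that add atoms: none
Why: Chemoselective O-acylation with an acid chloride and a hindered weak base: collidine does not ionise the phenols, so the neutral primary alcohol should be the best nucleophile present, the ring A phenol being tied up in a hydrogen bond and the ring B phenol flanked by the aryloxy group.

## Compound list

1 | but-3-en-2-one (methyl vinyl ketone) | CC(=O)C=C | starting material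
2 | formaldehyde | C=O | starting material
3 | 3-(hydroxymethyl)but-3-en-2-one | CC(=O)C(=C)CO | intermediate
4 | 3-{[(tert-butyldimethylsilyl)oxy]methyl}but-3-en-2-one | CC(=O)C(=C)CO[Si](C)(C)C(C)(C)C | intermediate
5 | 3,4-dibromo-3-{[(tert-butyldimethylsilyl)oxy]methyl}butan-2-one (racemic, not isolated) | CC(=O)C(Br)(CBr)CO[Si](C)(C)C(C)(C)C | intermediate
6 | (E)-4-bromo-3-{[(tert-butyldimethylsilyl)oxy]methyl}but-3-en-2-one | CC(=O)/C(CO[Si](C)(C)C(C)(C)C)=C/Br | intermediate
7 | methyl 2,6-dihydroxy-4-methylbenzoate | COC(=O)c1c(O)cc(C)cc1O | starting material
8 | methyl 2-{[(1E)-2-{[(tert-butyldimethylsilyl)oxy]methyl}-3-oxobut-1-en-1-yl]oxy}-6-hydroxy-4-methylbenzoate | CC(=O)/C(CO[Si](C)(C)C(C)(C)C)=C/Oc1cc(C)cc(O)c1C(=O)OC | intermediate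
9 | methyl 2-{[(1E)-2-{[(tert-butyldimethylsilyl)oxy]methyl}-6,6,6-trifluoro-3,5-dioxohex-1-en-1-yl]oxy}-6-hydroxy-4-methylbenzoate (not isolated) | O=C(CC(=O)C(F)(F)F)/C(CO[Si](C)(C)C(C)(C)C)=C/Oc1cc(C)cc(O)c1C(=O)OC | intermediate
10 | methyl 2-{[(1E)-4-diazo-2-{[(tert-butyldimethylsilyl)oxy]methyl}-3-oxobut-1-en-1-yl]oxy}-6-hydroxy-4-methylbenzoate | [N-]=[N+]=CC(=O)/C(CO[Si](C)(C)C(C)(C)C)=C/Oc1cc(C)cc(O)c1C(=O)OC | intermediate
11 | chloroacetaldehyde dimethyl acetal (2-chloro-1,1-dimethoxyethane) | COC(CCl)OC | starting material
12 | sodium methoxyacetylide (not isolated) | [Na+].[C-]#COC | intermediate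
13 | methoxyacetylene (methoxyethyne) | COC#C | intermediate
14 | methyl 2-{[(1Z)-2-{[(tert-butyldimethylsilyl)oxy]methyl}-4-oxobuta-1,3-dien-1-yl]oxy}-6-hydroxy-4-methylbenzoate (vinylketene, not isolated) | O=C=C/C(CO[Si](C)(C)C(C)(C)C)=C/Oc1cc(C)cc(O)c1C(=O)OC | intermediate
15 | methyl 2-{[(1Z)-3-[(tert-butyldimethylsilyl)oxy]-2-(2-methoxy-4-oxocyclobut-2-en-1-yl)prop-1-en-1-yl]oxy}-6-hydroxy-4-methylbenzoate (racemic, not isolated) | COC1=CC(=O)C1/C(CO[Si](C)(C)C(C)(C)C)=C/Oc1cc(C)cc(O)c1C(=O)OC | intermediate
16 | methyl 2-{[(1Z,3E)-2-{[(tert-butyldimethylsilyl)oxy]methyl}-4-methoxy-6-oxohexa-1,3,5-trien-1-yl]oxy}-6-hydroxy-4-methylbenzoate (dienylketene, not isolated) | O=C=C/C(OC)=C\C(CO[Si](C)(C)C(C)(C)C)=C\Oc1cc(C)cc(O)c1C(=O)OC | intermediate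
17 | methyl 2-{[2-{[(tert-butyldimethylsilyl)oxy]methyl}-4-methoxy-6-oxocyclohexa-2,4-dien-1-yl]oxy}-6-hydroxy-4-methylbenzoate (racemic, not isolated) | COC1=CC(=O)C(Oc2cc(C)cc(O)c2C(=O)OC)C(CO[Si](C)(C)C(C)(C)C)=C1 | intermediate
18 | methyl 2-[2-{[(tert-butyldimethylsilyl)oxy]methyl}-6-hydroxy-4-methoxyphenoxy]-6-hydroxy-4-methylbenzoate | COC(=O)c1c(O)cc(C)cc1Oc1c(CO[Si](C)(C)C(C)(C)C)cc(OC)cc1O | intermediate
19 | methyl 2-hydroxy-6-[2-hydroxy-6-(hydroxymethyl)-4-methoxyphenoxy]-4-methylbenzoate | COC(=O)c1c(O)cc(C)cc1Oc1c(CO)cc(OC)cc1O | intermediate
20 | palmitoyl chloride (hexadecanoyl chloride) | CCCCCCCCCCCCCCCC(=O)Cl | starting material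
21 | betaethrin E, [3-hydroxy-2-(3-hydroxy-2-methoxycarbonyl-5-methylphenoxy)-5-methoxyphenyl]methyl hexadecanoate | CCCCCCCCCCCCCCCC(=O)OCc1cc(OC)cc(O)c1Oc1cc(C)cc(O)c1C(=O)OC | target

## Step count and least certain steps

Total: 9 steps. Longest linear sequence: 8 steps (steps 1 to 5, then 7 to 9); step 6 is a one-step side branch.

**Step 7 (key step).** The vinylketene may be lost to paths other than the [2+2] addition. The phenol of 18, as it forms, or that of 10 could be acylated by the ketene. The aryl enol ether chromophore could absorb light and react, and the volatile 13 could be depleted from solution. The fallback abandons the annulation and makes the diaryl ether by Ullmann coupling; it sets out from 7.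
- Coupling of 7 with 3-(benzyloxy)-2-bromo-5-methoxybenzaldehyde F1 (CuI, picolinic acid, K3PO4, DMSO, 90 °C) should give methyl 2-[2-(benzyloxy)-6-formyl-4-methoxyphenoxy]-6-hydroxy-4-methylbenzoate F2.
- Reduction with NaBH4 in MeOH should give methyl 2-[2-(benzyloxy)-6-(hydroxymethyl)-4-methoxyphenoxy]-6-hydroxy-4-methylbenzoate F3.
- Hydrogenolysis of the benzyl ether (H2, Pd/C, EtOAc) returns to the route at 19.
- F1 would need a preparation of its own, and the crowded coupling is the weak point of this fallback.

**Step 3.** HBr could be lost in the wrong direction, with the proton taken from the silyloxymethyl arm to give an enol silyl ether with an allylic bromide. Acid released during bromination could also remove the silyl group. The fallback replaces bromination-elimination by a three-component iodo-aldol reaction; it sets out from 2.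
- But-3-yn-2-one, MgI2 and anhydrous monomeric 2 in CH2Cl2 should give (Z)-3-(hydroxymethyl)-4-iodobut-3-en-2-one F4, in which the halogen position is fixed by the mechanism.
- Silylation as in step 2 gives (Z)-3-{[(tert-butyldimethylsilyl)oxy]methyl}-4-iodobut-3-en-2-one F5.
- F5 takes the place of 6 in step 4 and the route is rejoined at 8.

**Step 4.** Substitution could continue at the second hydroxyl, or aryloxy groups could be exchanged between molecules by repeated addition-elimination, because both phenols of 7 are free under basic conditions. The fallback uses temporary benzyl protection; it sets out from 7.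
- Monobenzylation (BnBr, K2CO3, acetone) gives methyl 2-(benzyloxy)-6-hydroxy-4-methylbenzoate F6.
- Addition-elimination with 6 (Cs2CO3, DMF) gives methyl 2-(benzyloxy)-6-{[(1E)-2-{[(tert-butyldimethylsilyl)oxy]methyl}-3-oxobut-1-en-1-yl]oxy}-4-methylbenzoate F7.
- Diazo transfer as in step 5 gives methyl 2-(benzyloxy)-6-{[(1E)-4-diazo-2-{[(tert-butyldimethylsilyl)oxy]methyl}-3-oxobut-1-en-1-yl]oxy}-4-methylbenzoate F8.
- Benzannulation as in step 7 gives methyl 2-(benzyloxy)-6-[2-{[(tert-butyldimethylsilyl)oxy]methyl}-6-hydroxy-4-methoxyphenoxy]-4-methylbenzoate F9.
- Hydrogenolysis (H2, Pd/C, EtOAc, stopped after one equivalent of hydrogen) returns to the route at 18, at the cost of two extra steps.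

**Step 5.** The enol ether could be cleaved, because the beta carbon of the vinylogous ester is open to attack by amide, amine or hydroxide with loss of the phenoxide. C-acylation of the dianion could also be incomplete if the phenoxide takes up the trifluoroacetylating agent. The fallback reverses the order of events; it sets out from 6.
- The same two-stage diazo transfer on 6 (one equivalent of base) should give (E)-4-bromo-1-diazo-3-{[(tert-butyldimethylsilyl)oxy]methyl}but-3-en-2-one F10.
- Addition-elimination of 7 on F10 (K2CO3, DMF) returns to the route at 10, so the aryl enol ether and the phenol never meet the strong base.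

**Step 9.** The ring B phenol could be acylated in competition, or a second acylation could follow, if the acid chloride is not consumed fast enough by the primary alcohol. The fallback is a Mitsunobu esterification of 19 with palmitic acid (PPh3, DIAD, THF, 0 °C). It activates the alcohol and not the acid, so a phenol cannot be acylated. It leads from 19 directly to 21 and makes no new intermediate.

## Further compounds

F1 | step 7 | 3-(benzyloxy)-2-bromo-5-methoxybenzaldehyde | O=Cc1cc(OC)cc(OCc2ccccc2)c1Br
F2 | step 7 | methyl 2-[2-(benzyloxy)-6-formyl-4-methoxyphenoxy]-6-hydroxy-4-methylbenzoate | COC(=O)c1c(O)cc(C)cc1Oc1c(C=O)cc(OC)cc1OCc1ccccc1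
F3 | step 7 | methyl 2-[2-(benzyloxy)-6-(hydroxymethyl)-4-methoxyphenoxy]-6-hydroxy-4-methylbenzoate | COC(=O)c1c(O)cc(C)cc1Oc1c(CO)cc(OC)cc1OCc1ccccc1
F4 | step 3 | (Z)-3-(hydroxymethyl)-4-iodobut-3-en-2-one | CC(=O)/C(CO)=C\I
F5 | step 3 | (Z)-3-{[(tert-butyldimethylsilyl)oxy]methyl}-4-iodobut-3-en-2-one | CC(=O)/C(CO[Si](C)(C)C(C)(C)C)=C\I
F6 | step 4 | methyl 2-(benzyloxy)-6-hydroxy-4-methylbenzoate | COC(=O)c1c(O)cc(C)cc1OCc1ccccc1
F7 | step 4 | methyl 2-(benzyloxy)-6-{[(1E)-2-{[(tert-butyldimethylsilyl)oxy]methyl}-3-oxobut-1-en-1-yl]oxy}-4-methylbenzoate | CC(=O)/C(CO[Si](C)(C)C(C)(C)C)=C/Oc1cc(C)cc(OCc2ccccc2)c1C(=O)OC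
F8 | step 4 | methyl 2-(benzyloxy)-6-{[(1E)-4-diazo-2-{[(tert-butyldimethylsilyl)oxy]methyl}-3-oxobut-1-en-1-yl]oxy}-4-methylbenzoate | O=C(C=[N+]=[N-])/C(CO[Si](C)(C)C(C)(C)C)=C/Oc1cc(C)cc(OCc2ccccc2)c1C(=O)OC
F9 | step 4 | methyl 2-(benzyloxy)-6-[2-{[(tert-butyldimethylsilyl)oxy]methyl}-6-hydroxy-4-methoxyphenoxy]-4-methylbenzoate | COC(=O)c1c(OCc2ccccc2)cc(C)cc1Oc1c(CO[Si](C)(C)C(C)(C)C)cc(OC)cc1O
F10 | step 5 | (E)-4-bromo-1-diazo-3-{[(tert-butyldimethylsilyl)oxy]methyl}but-3-en-2-one | [N-]=[N+]=CC(=O)/C(CO[Si](C)(C)C(C)(C)C)=C/Br
F0 | step 9 | none | none
A1 | alternative 1 | methyl 6-[2-(allyloxy)-4-methoxy-6-(palmitoyloxymethyl)phenoxy]-2-hydroxy-4-methylbenzoate | COC(=O)c1c(O)cc(C)cc1Oc1c(COC(=O)CCCCCCCCCCCCCCC)cc(OC)cc1OCC=C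
A2 | alternative 1 | {3-(allyloxy)-2-[(1-chloro-3-oxobut-1-en-1-yl)oxy]-5-methoxyphenyl}methyl hexadecanoate (either double-bond geometry) | CC(=O)C=C(Cl)Oc1c(COC(=O)CCCCCCCCCCCCCCC)cc(OC)cc1OCC=C
A3 | alternative 1 | methyl 3-oxo-4-(triphenylphosphoranylidene)butanoate | COC(=O)CC(=O)C=P(c1ccccc1)(c1ccccc1)c1ccccc1
A4 | alternative 2 | 2-(benzyloxy)-6-[2-(benzyloxy)-4-methoxy-6-(tert-butyldimethylsilyloxymethyl)phenoxy]-4-methylbenzoic acid | Cc1cc(OCc2ccccc2)c(C(=O)O)c(Oc2c(CO[Si](C)(C)C(C)(C)C)cc(OC)cc2OCc2ccccc2)c1
A5 | alternative 2 | 3-(benzyloxy)-5-methyl-2-(trimethylsilyl)phenyl trifluoromethanesulfonate | Cc1cc(OCc2ccccc2)c([Si](C)(C)C)c(OS(=O)(=O)C(F)(F)F)c1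
A6 | alternative 2 | 2-(benzyloxy)-6-{[(tert-butyldimethylsilyl)oxy]methyl}-4-methoxyphenol | COc1cc(CO[Si](C)(C)C(C)(C)C)c(O)c(OCc2ccccc2)c1
A7 | alternative 2 | carbon dioxide | O=C=O
A8 | alternative 3 | racemic trans-2-(benzyloxy)-6-[2,4-dioxo-6-(tert-butyldimethylsilyloxymethyl)cyclohexyloxy]-4-methylbenzoic acid (one enantiomer drawn) | O=C1CC(=O)[C@@H](Oc2cc(C)cc(OCc3ccccc3)c2C(=O)O)[C@H](CO[Si](C)(C)C(C)(C)C)C1
A9 | alternative 3 | 2-(benzyloxy)-4-methyl-6-(2-oxopropoxy)benzoic acid | CC(=O)COc1cc(C)cc(OCc2ccccc2)c1C(=O)O
A10 | alternative 3 | ethyl (E)-4-[(tert-butyldimethylsilyl)oxy]but-2-enoate | CCOC(=O)/C=C/CO[Si](C)(C)C(C)(C)C
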